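**Remarks.** Atom numbers follow the chamigrane skeleton (spiro[5.5]undecane: ring B = C1–C5, spiro carbon C6, ring A = C7–C11; C12/C13 are the methyls on C11, C14 the exocyclic methylene carbon on C7, C15 the methyl on C3). In this numbering the target is (2R,3R,6S,10R). Assumption: compounds 1, 4 and 5 and all reagents are commercial; the sense of induction of the chiral reagents in steps 1 and 9 is assigned by analogy, and the mirror-image ligand or base is used if the sense proves opposite.

## The problem

The target is a spiro[5.5]undecane whose spiro carbon C6 is bonded to the quaternary C11 (gem-dimethyl) and to the sp2 carbon C7. The C6–C11 bond between two fully substituted carbons is the one that resists closure. There are four stereocentres: C10 (a secondary bromide next to C11, where substitution with inversion is not available), C6, and the trans C2-chloride/C3-bromide pair on ring B. In that pair bromine sits on the tertiary carbon, the reverse of what Markovnikov addition of BrCl to a 1-methylcyclohexene gives. C6 is a stereocentre only because C2 and C3 are substituted; the arms C1–C2 and C5–C4 of ring B are otherwise identical, so the relation between C10 and C2/C3 must pass through a centre with no handle of its own.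

The plan turns this into the enabling feature. With C3 at the ketone level, ring B has a local mirror plane through C3 and C6. An exocyclic C6=C7 alkene on such a ring has no E/Z isomers, and C10 can be the only stereocentre when the C6–C11 bond is made by opening a C10/C11 bromonium ion at C11. On ring B the quaternary C11 behaves like a tert-butyl group and stays equatorial, C7 is axial, and in that chair the target has C3–Br and C2–Cl trans-diaxial with chlorine syn-axial to C7. This gives the handle for setting C2 and C3 from C6.

The tertiary bromide (ionisation, elimination, 1,2-interchange with the vicinal chlorine on heating) and the exocyclic C7=C14 alkene (acid moves it into the ring or adds HX) will not survive rough treatment. The ring-B halogens therefore come last, cold, without base and with as few protons as possible.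

## Retrosynthesis

**C3–Br (23 ⇒ 20).** The last bond cut is C3–Br, leading back to the chlorohydrin 20. Direct BrCl addition to the alkene 18 would require chloride to open a bromonium ion at the secondary C2 against Markovnikov's rule. With chlorine placed first, bromide captures the chlorine-bridged C3 cation 22 at the tertiary carbon, axially and anti to chlorine, so the Markovnikov and trans-diaxial demands coincide. The forward step must ionise a tertiary C–O bond (as the silyl ether 21) without protonating the exocyclic alkene.

**C2–Cl and the oxygen (20 ⇒ 19 ⇒ 18).** The C2–Cl bond is cut to the epoxide 19, whose opening at the secondary carbon is both the SN2 and the trans-diaxial mode. Epoxide 19 comes from 18 by peracid attack on the ring-B face opposite the axial C7. This removes two stereocentres: 18 has only C6 and C10.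

**C3–CH3 and the stereogenicity of C6 (18 ⇒ 17 ⇒ 15).** The C3–C15 bond is cut to the enol triflate 17, and the C2=C3 enol double bond is then removed to give ketone 15, in which ring B is mirror-symmetric and C6 is not a stereocentre. The forward reaction, a chiral lithium amide choosing H-2 over H-4, sets C6 under reagent control. The neighbouring cuts (cycloaddition or cation closure onto an unsymmetrical ring B) would have to set C6 in a C–C bond-forming step with only remote bias.

**Ring A, C6–C11 (15 ⇒ 14 ⇒ 12).** Ketone 15 is unmasked from the ketal 14. Cutting C6–C11 in 14, with the C7=C14 alkene traced to an allylsilane, gives the monocyclic 12 with a single stereocentre and no alkene geometry. The forward step ionises the tertiary chloride of 12 to the bromonium ion 13 and closes ring A through C6. It asks for C-alkylation at a fully substituted carbon and for survival of the allylsilane until the cation is formed.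

**The tetrasubstituted allylsilane (12 ⇒ 11 ⇒ 9).** The C14–C7 bond is cut to the enol triflate 11. The triflate comes from enone 9 by conjugate reduction through enolate 10, because direct enolisation of a saturated ketone would go to C8 and not to the ring carbon C6.

**C8–C9 and the chiral fragment (9 ⇒ 7 + 3; 3 ⇒ 2 ⇒ 1; 7 ⇒ 4 + 5).** Cutting C8–C9 gives the enolate 8 of the methyl enone 7 and the triflate 3. Triflate 3 carries C10 and is made from prenol 1 through the bromochloro alcohol 2. Enone 7 comes from the enol triflate 4 and the stannane 5. The halogenated fragment can only be the electrophile, since a carbanion at C9 would expel the C10 bromide.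

## Roads not taken

**Alternative 1: Diels–Alder closure of ring B (the most obvious cut).** Bonds C1–C6 and C4–C5 are cut. The α-methylene ketone A1 (ring A with the C10 bromide in place) would add isoprene A2 to give the spiro ketone A3, to be methylenated to 18.
- The cycloaddition would have to set C6 against C10 by facial selectivity on an exocyclic alkene flanked by the gem-dimethyl carbon, with an equatorial bromide two atoms away as the only bias.
- A1 is hindered and prone to self-condensation.
- A3 needs methylenation of a ketone next to the spiro carbon in the presence of a γ-bromide, which basic ylides can eliminate or cyclise.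
- The chosen plan sets C6 by reagent control and obtains C7=C14 from the ring closure itself.

**Alternative 2: biomimetic closure of ring A onto an unsymmetrical ring B.** The C6–C11 bond of 18 is cut to (E)-γ-bisabolene A4, to be cyclised with an electrophilic bromine reagent.
- Three alkenes compete for the reagent, and the tetrasubstituted one is the most nucleophilic.
- C10 would need a chiral bromine source.
- The C6/C10 relation is dictated by the geometry of the C6=C7 alkene of A4, whose isomers differ only in the remote position of the ring alkene.
- Proton loss would give the endocyclic isomer A5 beside 18.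
- The chosen plan answers these by internal ionisation of a preset bromochloride, by the symmetry of ring B, and by silicon.

**Alternative 3: spiro centre first by enantioselective allylation, ring B by metathesis.** C2=C3 is cut by ring-closing metathesis and C6–C1 by decarboxylative allylic alkylation (zerovalent palladium, chiral phosphinooxazoline). The α-quaternary ketone A6 would give the spiro ketone A7 with the second-generation Grubbs catalyst.
- C6 is set well, but the C10 bromide must then be introduced at a secondary carbon next to the quaternary C11, where displacement of an oxygen leaving group with inversion fails or rearranges.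
- The C10/C6 relation would need separate control, and the step count rises.
- The chosen plan makes the C10–Br bond by bromonium opening at the adjacent tertiary carbon, the reaction that forms such bonds reliably.

Key step: step 7

## Route

**Step 1**
Reactants: 1 3-methylbut-2-en-1-ol (prenol)
Product: 2 (2R)-2-bromo-3-chloro-3-methylbutan-1-ol
Conditions: NBS, ClTi(OiPr)3, chiral tridentate salicylaldimine amino-alcohol ligand (20 mol %, the enantiomer that gives 2R), hexanes, −20 °C
Reagents that add atoms: N-bromosuccinimide, O=C1CCC(=O)N1Br; chlorotitanium triisopropoxide, CC(C)O[Ti](Cl)(OC(C)C)OC(C)C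
Why: Catalytic enantioselective bromochlorination of an allylic alcohol: the titanium-bound alkoxide receives bromine from NBS and chloride from titanium anti to it, chloride going to the distal tertiary carbon (also the Markovnikov position); the chiral ligand on titanium sets C2 of 2, the later C10.

**Step 2**
Reactants: 2 (2R)-2-bromo-3-chloro-3-methylbutan-1-ol
Product: 3 (2R)-2-bromo-3-chloro-3-methylbutyl trifluoromethanesulfonate
Conditions: Tf2O, 2,6-lutidine, CH2Cl2, −78 °C
Reagents that add atoms: trifluoromethanesulfonic anhydride, O=S(=O)(OS(=O)(=O)C(F)(F)F)C(F)(F)F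
Why: Standard O-sulfonylation at low temperature; the stereocentre is not touched and the primary triflate is used at once.

**Step 3**
Reactants: 4 1,4-dioxaspiro[4.5]dec-7-en-8-yl trifluoromethanesulfonate; 5 tributyl(1-ethoxyvinyl)stannane
Product: 7 1-(1,4-dioxaspiro[4.5]dec-7-en-8-yl)ethan-1-one, via ethoxyvinyl diene 6 (not isolated)
Conditions: Pd(PPh3)4 (3 mol %), LiCl, THF, 65 °C; then 5% aq. oxalic acid, THF, 0 °C
Reagents that add atoms: water, O
Why: Stille coupling of an enol triflate with an acyl-anion equivalent; the enol ether of 6 hydrolyses far faster than the dioxolane and gives the conjugated methyl ketone.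

**Step 4**
Reactants: 7 1-(1,4-dioxaspiro[4.5]dec-7-en-8-yl)ethan-1-one; 3 (2R)-2-bromo-3-chloro-3-methylbutyl trifluoromethanesulfonate
Product: 9 (4R)-4-bromo-5-chloro-5-methyl-1-(1,4-dioxaspiro[4.5]dec-7-en-8-yl)hexan-1-one, via lithium enolate 8 (not isolated)
Conditions: lithium diisopropylamide, THF, −78 °C; then 3, DMPU, −78 → −40 °C
Reagents that add atoms: none
Why: Kinetic deprotonation of the enone at the methyl group gives the cross-conjugated enolate 8, which is alkylated by the primary triflate (SN2) to form the C8–C9 bond; the C10 stereocentre is a spectator.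

**Step 5**
Reactants: 9 (4R)-4-bromo-5-chloro-5-methyl-1-(1,4-dioxaspiro[4.5]dec-7-en-8-yl)hexan-1-one
Product: 11 (4R)-4-bromo-5-chloro-1-(1,4-dioxaspiro[4.5]decan-8-ylidene)-5-methylhexyl trifluoromethanesulfonate, via lithium enolate 10 (not isolated)
Conditions: LiBH(sec-Bu)3, THF, −78 °C; then N-(5-chloropyridin-2-yl)bis(trifluoromethanesulfonimide), −78 → 0 °C
Reagents that add atoms: N-(5-chloropyridin-2-yl)bis(trifluoromethanesulfonimide), Clc1ccc(nc1)N(S(=O)(=O)C(F)(F)F)S(=O)(=O)C(F)(F)F
Why: Conjugate hydride addition to a 1-acylcycloalkene gives the C6=C7 enolate 10 regiospecifically, and O-triflation freezes it; because ring B is mirror-symmetric again, the tetrasubstituted alkene has no geometrical isomers.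

**Step 6**
Reactants: 11 (4R)-4-bromo-5-chloro-1-(1,4-dioxaspiro[4.5]decan-8-ylidene)-5-methylhexyl trifluoromethanesulfonate
Product: 12 [(5R)-5-bromo-6-chloro-2-(1,4-dioxaspiro[4.5]decan-8-ylidene)-6-methylheptyl]trimethylsilane
Conditions: Me3SiCH2MgCl, Pd(PPh3)4 (5 mol %), THF, 0 °C → rt
Reagents that add atoms: (trimethylsilyl)methylmagnesium chloride, C[Si](C)(C)C[Mg]Cl
Why: Kumada coupling of an enol triflate with Me3SiCH2MgCl, the standard route to allylsilanes; oxidative addition to the enol triflate is far faster than any reaction of the hindered secondary bromide or the tertiary chloride.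

**Step 7**
Reactants: 12 [(5R)-5-bromo-6-chloro-2-(1,4-dioxaspiro[4.5]decan-8-ylidene)-6-methylheptyl]trimethylsilane
Product: 14 (10R)-10-bromo-9,9-dimethyl-13-methylidene-1,4-dioxadispiro[4.2.5.2]pentadecane, via bromonium ion 13 (not isolated)
Conditions: (CF3)2CHOH (0.01 M), 2,6-di-tert-butyl-4-methylpyridine, 0 °C → rt
Reagents that add atoms: none
Why: In hexafluoroisopropanol the tertiary C11–Cl bond of 12 ionises with anti-periplanar participation of the C10 bromine and gives the configurationally defined bromonium ion 13 without any external electrophile, so the electron-rich allylsilane never meets a bromine reagent. C6, the γ-carbon of the allylsilane, opens 13 at the tertiary C11 and closes ring A in a 6-endo mode (both alkene carbons C6 and C7 end up in the ring) through a chair with the C10–Br bond equatorial. The charge developing at C7 is β to silicon and is discharged by loss of the silyl group, which fixes the new double bond as the exocyclic C7=C14 methylene and excludes the endocyclic isomer. The closest known reaction types are the solvolytic bromonium cyclisation of vicinal bromochlorides onto alkene or enol nucleophiles and the allylsilane-terminated cation–olefin cyclisation. No new stereocentre is formed: C10 keeps the configuration set in step 1 because its C–Br bond is never broken, and C6 is not yet stereogenic because ring B is mirror-symmetric. The step needs attack at C11 and not C10 (secured by the tertiary/secondary difference and the six-membered chair) and C-alkylation through C6 in preference to proton loss from 13 (secured by the nucleophilicity of the allylsilane); the hindered pyridine keeps the medium from protodesilylating 12.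

**Step 8**
Reactants: 14 (10R)-10-bromo-9,9-dimethyl-13-methylidene-1,4-dioxadispiro[4.2.5.2]pentadecane
Product: 15 (10R)-10-bromo-11,11-dimethyl-7-methylidenespiro[5.5]undecan-3-one
Conditions: pyridinium p-toluenesulfonate (cat.), acetone/H2O, 50 °C
Reagents that add atoms: water, O
Why: Acid-catalysed ketal hydrolysis; the acid is too weak to move the exocyclic alkene into the ring or to ionise the secondary bromide.

**Step 9**
Reactants: 15 (10R)-10-bromo-11,11-dimethyl-7-methylidenespiro[5.5]undecan-3-one
Product: 17 (6S,10R)-10-bromo-11,11-dimethyl-7-methylidenespiro[5.5]undec-2-en-3-yl trifluoromethanesulfonate, via lithium enolate 16 (not isolated)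
Conditions: (R,R)-bis(1-phenylethyl)amine hydrochloride, n-BuLi (2 equiv), THF, −78 → 0 °C, then 15, −100 °C; then N-(5-chloropyridin-2-yl)bis(trifluoromethanesulfonimide), −100 → −40 °C
Reagents that add atoms: N-(5-chloropyridin-2-yl)bis(trifluoromethanesulfonimide), Clc1ccc(nc1)N(S(=O)(=O)C(F)(F)F)S(=O)(=O)C(F)(F)F
Why: Group-selective deprotonation of a conformationally biased 4,4-disubstituted cyclohexanone by a chiral lithium amide (in the presence of LiCl): the base removes axial H-2 in preference to axial H-4 and so turns C6 into a stereocentre under reagent control, the sense (6S) being assigned by analogy with 4-tert-butylcyclohexanone with C11 in the place of the tert-butyl group. O-Triflation of enolate 16 fixes the position of the double bond.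

**Step 10**
Reactants: 17 (6S,10R)-10-bromo-11,11-dimethyl-7-methylidenespiro[5.5]undec-2-en-3-yl trifluoromethanesulfonate
Product: 18 (6S,10R)-10-bromo-3,11,11-trimethyl-7-methylidenespiro[5.5]undec-2-ene (10-bromo-β-chamigrene)
Conditions: MeZnCl, Pd(PPh3)4 (5 mol %), THF, rt → 40 °C
Reagents that add atoms: methylzinc chloride, C[Zn]Cl
Why: Negishi coupling of the enol triflate without movement of the double bond; the unactivated secondary bromide does not undergo oxidative addition with this catalyst.

**Step 11**
Reactants: 18 (6S,10R)-10-bromo-3,11,11-trimethyl-7-methylidenespiro[5.5]undec-2-ene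
Product: 19 (2S,3R,6S,10R)-10-bromo-2,3-epoxy-3,11,11-trimethyl-7-methylidenespiro[5.5]undecane
Conditions: mCPBA (1.0 equiv), CH2Cl2, −20 → 0 °C
Reagents that add atoms: 3-chloroperbenzoic acid, OOC(=O)c1cccc(Cl)c1
Why: Peracid epoxidation is faster at the trisubstituted ring alkene than at the hindered 1,1-disubstituted exocyclic one. On ring B the quaternary C11 is equatorial and C7 pseudo-axial, so the peracid should approach the face opposite C7 and place oxygen cis to C11.

**Step 12**
Reactants: 19 (2S,3R,6S,10R)-10-bromo-2,3-epoxy-3,11,11-trimethyl-7-methylidenespiro[5.5]undecane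
Product: 20 (2R,3R,6S,10R)-10-bromo-2-chloro-3,11,11-trimethyl-7-methylidenespiro[5.5]undecan-3-ol
Conditions: LiCl, AcOH, THF, rt → 40 °C
Reagents that add atoms: lithium chloride, [Li+].[Cl-]
Why: SN2-type opening of the epoxide by chloride at the secondary carbon C2 with inversion. In the chair that keeps C11 equatorial this is also the trans-diaxial (Fürst–Plattner) mode, so the steric and stereoelectronic preferences coincide and leave the C3 oxygen axial, anti-periplanar to the new C–Cl bond.

**Step 13**
Reactants: 20 (2R,3R,6S,10R)-10-bromo-2-chloro-3,11,11-trimethyl-7-methylidenespiro[5.5]undecan-3-ol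
Product: 23 (2R,3R,6S,10R)-3,10-dibromo-2-chloro-3,11,11-trimethyl-7-methylidenespiro[5.5]undecane, via trimethylsilyl ether 21 (not isolated), via chloronium ion 22 (not isolated)
Conditions: Me3SiOTf, 2,6-lutidine, CH2Cl2, −78 °C, aqueous work-up; then BBr3, 2,6-di-tert-butyl-4-methylpyridine, CH2Cl2, −78 → −40 °C
Reagents that add atoms: boron tribromide, BrB(Br)Br
Why: Lewis-acid conversion of a tertiary silyl ether into the bromide without a Brønsted acid, the hindered pyridine trapping stray HBr so that the exocyclic alkene is not protonated. The C3–O bond of 21 ionises with participation of the anti-periplanar axial C2 chlorine to the bridged cation 22, which bromide opens at the tertiary carbon, axially and anti to chlorine; C3 is substituted with net retention and bromine ends trans to chlorine, the Markovnikov and the trans-diaxial mode at once.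

## Compound list

1 | 3-methylbut-2-en-1-ol (prenol) | CC(C)=CCO | starting material
2 | (2R)-2-bromo-3-chloro-3-methylbutan-1-ol | OC[C@@H](Br)C(C)(C)Cl | intermediate
3 | (2R)-2-bromo-3-chloro-3-methylbutyl trifluoromethanesulfonate | FC(F)(F)S(=O)(=O)OC[C@@H](Br)C(C)(C)Cl | intermediate
4 | 1,4-dioxaspiro[4.5]dec-7-en-8-yl trifluoromethanesulfonate | O=S(=O)(OC1=CCC2(CC1)OCCO2)C(F)(F)F | starting material
5 | tributyl(1-ethoxyvinyl)stannane | CCCC[Sn](CCCC)(CCCC)C(=C)OCC | starting material
6 | 8-(1-ethoxyvinyl)-1,4-dioxaspiro[4.5]dec-7-ene (not isolated) | CCOC(=C)C1=CCC2(CC1)OCCO2 | intermediate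
7 | 1-(1,4-dioxaspiro[4.5]dec-7-en-8-yl)ethan-1-one | CC(=O)C1=CCC2(CC1)OCCO2 | intermediate
8 | lithium 1-(1,4-dioxaspiro[4.5]dec-7-en-8-yl)ethen-1-olate (not isolated) | C=C(O[Li])C1=CCC2(CC1)OCCO2 | intermediate
9 | (4R)-4-bromo-5-chloro-5-methyl-1-(1,4-dioxaspiro[4.5]dec-7-en-8-yl)hexan-1-one | CC(C)(Cl)[C@H](Br)CCC(=O)C1=CCC2(CC1)OCCO2 | intermediate
10 | lithium (4R)-4-bromo-5-chloro-1-(1,4-dioxaspiro[4.5]decan-8-ylidene)-5-methylhexan-1-olate (not isolated) | CC(C)(Cl)[C@H](Br)CCC(O[Li])=C1CCC2(CC1)OCCO2 | intermediate
11 | (4R)-4-bromo-5-chloro-1-(1,4-dioxaspiro[4.5]decan-8-ylidene)-5-methylhexyl trifluoromethanesulfonate | CC(C)(Cl)[C@H](Br)CCC(OS(=O)(=O)C(F)(F)F)=C1CCC2(CC1)OCCO2 | intermediate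
12 | [(5R)-5-bromo-6-chloro-2-(1,4-dioxaspiro[4.5]decan-8-ylidene)-6-methylheptyl]trimethylsilane | CC(C)(Cl)[C@H](Br)CCC(C[Si](C)(C)C)=C1CCC2(CC1)OCCO2 | intermediate
13 | bromonium ion of 12, (R)-configured 2,2-dimethyl-3-alkylbromiranium chloride (not isolated) | CC1(C)[Br+][C@@H]1CCC(C[Si](C)(C)C)=C1CCC2(CC1)OCCO2.[Cl-] | intermediate
14 | (10R)-10-bromo-9,9-dimethyl-13-methylidene-1,4-dioxadispiro[4.2.5.2]pentadecane | C=C1CC[C@@H](Br)C(C)(C)C12CCC3(CC2)OCCO3 | intermediate
15 | (10R)-10-bromo-11,11-dimethyl-7-methylidenespiro[5.5]undecan-3-one | C=C1CC[C@@H](Br)C(C)(C)C12CCC(=O)CC2 | intermediate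
16 | lithium (6S,10R)-10-bromo-11,11-dimethyl-7-methylidenespiro[5.5]undec-2-en-3-olate (not isolated) | C=C1CC[C@@H](Br)C(C)(C)[C@]12CCC(O[Li])=CC2 | intermediate
17 | (6S,10R)-10-bromo-11,11-dimethyl-7-methylidenespiro[5.5]undec-2-en-3-yl trifluoromethanesulfonate | C=C1CC[C@@H](Br)C(C)(C)[C@]12CCC(OS(=O)(=O)C(F)(F)F)=CC2 | intermediate
18 | (6S,10R)-10-bromo-3,11,11-trimethyl-7-methylidenespiro[5.5]undec-2-ene (10-bromo-β-chamigrene) | C=C1CC[C@@H](Br)C(C)(C)[C@]12CCC(C)=CC2 | intermediate
19 | (2S,3R,6S,10R)-10-bromo-2,3-epoxy-3,11,11-trimethyl-7-methylidenespiro[5.5]undecane | C=C1CC[C@@H](Br)C(C)(C)[C@]12CC[C@@]3(C)O[C@H]3C2 | intermediate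
20 | (2R,3R,6S,10R)-10-bromo-2-chloro-3,11,11-trimethyl-7-methylidenespiro[5.5]undecan-3-ol | C=C1CC[C@@H](Br)C(C)(C)[C@]12CC[C@@](C)(O)[C@H](Cl)C2 | intermediate
21 | trimethylsilyl ether of 20 (not isolated) | C=C1CC[C@@H](Br)C(C)(C)[C@]12CC[C@@](C)(O[Si](C)(C)C)[C@H](Cl)C2 | intermediate
22 | C2/C3 chlorine-bridged cation (chloronium ion) derived from 21 (not isolated) | C=C1CC[C@@H](Br)C(C)(C)[C@]12CC[C@]3(C)[Cl+][C@@H]3C2 | intermediate
23 | (2R,3R,6S,10R)-3,10-dibromo-2-chloro-3,11,11-trimethyl-7-methylidenespiro[5.5]undecane | C=C1CC[C@@H](Br)C(C)(C)[C@]12CC[C@@](C)(Br)[C@H](Cl)C2 | target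

## Step count and risk

Total: 13 steps. Longest linear sequence: 12 steps (1 → 23 by steps 1, 2 and 4–13); step 3 is a one-step side branch.

**Step 7 (key step).** The allylsilane may be protodesilylated by the acidic solvent before ionisation. The bromonium ion may lose a proton or take chloride back. Ring closure may be slow because two fully substituted carbons are joined. Fallback from 9: the enolate 10 is silylated with tert-butyldimethylsilyl triflate to the tert-butyldimethylsilyl enol ether F1. F1 is an oxygen-substituted nucleophile of the kind already used in such solvolyses, and in hexafluoroisopropanol it should close to the spiro ketone ketal F2. Methylenation of F2 with Cp2TiMe2 (toluene, 70 °C) returns to the route at 14.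

**Step 13.** The β-chlorine retards ionisation of the tertiary C–O bond. Attack on the exocyclic alkene (addition of HBr, migration into the ring, capture of the C3 cation) or proton loss from C4 or C15 may then compete. Facial control is lost if the cation is not bridged. Fallback from 18, skipping 19 and 20: one-step bromochlorination with tetrabutylammonium dichlorobromate (CH2Cl2, −78 °C). It relies on bromine adding to the face opposite the axial C7 and on trans-diaxial opening by chloride at C2, and comes back at 23.

**Step 12.** Chloride may attack the tertiary C3 through a twist-boat (Markovnikov opening). The epoxide may rearrange under acid to a C2 ketone or a ring-contracted aldehyde. Attack syn-axial to C7 may be slow.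

**Step 11.** Facial selectivity may be poor, since the only bias is the axial C7 three atoms from the alkene. Over-oxidation of the exocyclic alkene is also possible. Fallback from 18, using the other face:
- the epoxide with oxygen cis to C7, F3, is opened by bromide (LiBr, AcOH) at the tertiary C3, which for this isomer is both the Markovnikov and the trans-diaxial mode, giving the bromohydrin F4;
- chlorination of F4 with Ph3P and N-chlorosuccinimide proceeds with retention through participation of the anti-periplanar bromine and comes back at 23.

**Step 9.** Discrimination between the C2 and C4 methylene groups may be insufficient, or the enolate may equilibrate before triflation, giving a mixture of C6 epimers. Fallback from 15: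
- dehydrogenation with 2-iodoxybenzoic acid (DMSO, 70 °C) gives the cross-conjugated dienone F5;
- a flavin-dependent ene-reductase (Old Yellow Enzyme family, NADPH recycled with glucose dehydrogenase) reduces one of its two C=C bonds group-selectively to the enone F6;
- conjugate reduction of F6 with LiBH(sec-Bu)3 and triflation as in step 5 return to the route at 17.

## Further compounds

F1 | step 7 | tert-butyl{[(4R)-4-bromo-5-chloro-1-(1,4-dioxaspiro[4.5]decan-8-ylidene)-5-methylhexyl]oxy}dimethylsilane | CC(C)(Cl)[C@H](Br)CCC(O[Si](C)(C)C(C)(C)C)=C1CCC2(CC1)OCCO2
F2 | step 7 | (10R)-10-bromo-9,9-dimethyl-1,4-dioxadispiro[4.2.5.2]pentadecan-13-one | O=C1CC[C@@H](Br)C(C)(C)C12CCC3(CC2)OCCO3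
F0 | step 13 | none | none
F3 | step 11 | (2R,3S,6S,10R)-10-bromo-2,3-epoxy-3,11,11-trimethyl-7-methylidenespiro[5.5]undecane | C=C1CC[C@@H](Br)C(C)(C)[C@]12CC[C@]3(C)O[C@@H]3C2
F4 | step 11 | (2R,3R,6S,10R)-3,10-dibromo-3,11,11-trimethyl-7-methylidenespiro[5.5]undecan-2-ol | C=C1CC[C@@H](Br)C(C)(C)[C@]12CC[C@@](C)(Br)[C@H](O)C2
F5 | step 9 | (10R)-10-bromo-11,11-dimethyl-7-methylidenespiro[5.5]undeca-1,4-dien-3-one | C=C1CC[C@@H](Br)C(C)(C)C12C=CC(=O)C=C2
F6 | step 9 | (6S,10R)-10-bromo-11,11-dimethyl-7-methylidenespiro[5.5]undec-1-en-3-one | C=C1CC[C@@H](Br)C(C)(C)[C@]12CCC(=O)C=C2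
A1 | alternative 1 | (4R)-4-bromo-3,3-dimethyl-2-methylidenecyclohexan-1-one | C=C1C(=O)CC[C@@H](Br)C1(C)C
A2 | alternative 1 | isoprene (2-methylbuta-1,3-diene) | C=CC(C)=C
A3 | alternative 1 | (6R,10R)-10-bromo-3,11,11-trimethylspiro[5.5]undec-2-en-7-one | O=C1CC[C@@H](Br)C(C)(C)[C@]12CCC(C)=CC2
A4 | alternative 2 | (E)-γ-bisabolene | CC1=CC/C(CC1)=C(\C)CCC=C(C)C
A5 | alternative 2 | (6S,10R)-10-bromo-α-chamigrene | CC1=CC[C@@H](Br)C(C)(C)[C@]12CCC(C)=CC2
A6 | alternative 3 | (2R)-2-allyl-3,3-dimethyl-2-(3-methylbut-3-en-1-yl)cyclohexan-1-one | C=CC[C@@]1(CCC(C)=C)C(=O)CCCC1(C)C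
A7 | alternative 3 | (6R)-3,11,11-trimethylspiro[5.5]undec-2-en-7-one | O=C1CCCC(C)(C)[C@]12CCC(C)=CC2
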